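## Retrosynthetic overview

1. C13=C14 is cut by an E-selective Wittig reaction between decalin aldehyde 25 and ester ylide 10, whose ester carbon becomes the CH2OH group. The methylidenecyclohexane ring of 10 is bought as 3-methylcyclohex-2-enone, and C17 is set by a decarboxylative asymmetric allylation.
2. Ring A (C1, C2, C3, C4, C5, C10) is cut at C4–C5. The forward step is a reductive, denitrogenative radical cyclisation of a 4-methylpent-4-enyl chain on C10 onto the tosylhydrazone of a C5 ketone in ring B.
3. Enabling feature: in ring A the gem-dimethyl quaternary C4 sits next to the ring-fusion methine C5–H. C4 is therefore a latent tertiary radical (isopropenyl end + H•), and C5–H is a latent ring-B carbonyl carbon whose oxygen is traded for C4 and H.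
4. Ring B (C5–C10) comes from (R)-linalool, which supplies the C8 carbinol centre, by Schenck ene/dehydration and ring-closing metathesis. C9 and C10 follow by conjugate addition anti to C8–O and enolate allylation anti to the C9 chain.
5. Order of rings: monocyclic ring (purchased), then ring B (step 9), then ring A (step 14, last).

Key step: step 14

Remark (numbering): the decalin is C1–C10 as in labdanes, with ring A = C1–C5 + C10 and ring B = C5–C10. The side chain is C11–C16 from C9, with CH2OH on C14. The monocyclic ring is C17–C22 (C17 stereocentre, C18 methylidene carbon, C22 gem-dimethyl carbon).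

Assumption: the (R,R) ligand in step 2 is taken to give the (S)-ketone; if the sense of induction is opposite, its antipode is used. Commercial (R)-(−)-linalool of high enantiomeric purity is assumed.

## Route

Step 1
Reactants: 1 3-methylcyclohex-2-en-1-one
Product: 3 allyl 3,3-dimethylcyclohex-1-en-1-yl carbonate, via lithium enolate 2 (not isolated)
Conditions: MeLi (2 equiv), CuI, Et2O, 0 °C; then allyl chloroformate, HMPA, −78 °C to rt
Reagents that add atoms: lithium dimethylcuprate [Li+].C[Cu-]C; allyl chloroformate C=CCOC(=O)Cl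
Why: Gilman conjugate addition builds the gem-dimethyl carbon and gives the enolate regiospecifically on the hindered side, and a chloroformate acylates a lithium enolate on oxygen (enol carbonate formation); no stereocentre is formed.

Step 2
Reactants: 3 allyl 3,3-dimethylcyclohex-1-en-1-yl carbonate
Product: 4 (S)-2-allyl-3,3-dimethylcyclohexan-1-one
Conditions: Pd2(dba)3·CHCl3 (cat.), (R,R)-ANDEN-phenyl bis(2-diphenylphosphinobenzamide) ligand (cat.), 1,4-dioxane, 23 °C
Reagents that add atoms: none
Why: Palladium-catalysed decarboxylative asymmetric allylic alkylation (Tsuji–Trost type) of an allyl enol carbonate releases enolate and π-allyl partner together under neutral conditions, so the chiral ligand pocket sets the α-tertiary stereocentre C17 (S) and no base is present to racemise it.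

Step 3
Reactants: 4 (S)-2-allyl-3,3-dimethylcyclohexan-1-one
Product: 5 (2S)-2-allyl-1,1-dimethyl-3-methylidenecyclohexane
Conditions: Ph3PCH3Br, KOtBu, toluene, 80 °C
Reagents that add atoms: methyltriphenylphosphonium bromide C[P+](c1ccccc1)(c1ccccc1)c1ccccc1.[Br-]
Why: Wittig methylenation; the ylide can enolise the ketone only towards the free CH2 side because the α-CH is flanked by the quaternary carbon, so the stereocentre should be kept.

Step 4
Reactants: 5 (2S)-2-allyl-1,1-dimethyl-3-methylidenecyclohexane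
Product: 7 (2S)-2-(3-iodopropyl)-1,1-dimethyl-3-methylidenecyclohexane, via alkylzirconocene 6 (not isolated)
Conditions: Cp2Zr(H)Cl, CH2Cl2, rt; then I2, 0 °C
Reagents that add atoms: iodine II
Why: Hydrozirconation is much faster at the monosubstituted than at the hindered 1,1-disubstituted alkene and puts zirconium on the terminal carbon, and iodinolysis of the C–Zr bond gives the primary iodide.

Step 5
Reactants: 7 (2S)-2-(3-iodopropyl)-1,1-dimethyl-3-methylidenecyclohexane
Product: 8 {3-[(1S)-2,2-dimethyl-6-methylidenecyclohexyl]propyl}triphenylphosphonium iodide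
Conditions: PPh3, MeCN, reflux
Reagents that add atoms: triphenylphosphine c1ccc(cc1)P(c1ccccc1)c1ccccc1
Why: SN2 quaternisation of triphenylphosphine by a primary iodide under neutral conditions that leave the exocyclic alkene in place.

Step 6
Reactants: 8 {3-[(1S)-2,2-dimethyl-6-methylidenecyclohexyl]propyl}triphenylphosphonium iodide
Product: 10 ethyl 4-[(1S)-2,2-dimethyl-6-methylidenecyclohexyl]-2-(triphenyl-λ5-phosphanylidene)butanoate, via ylide 9 (not isolated)
Conditions: NaHMDS (2 equiv), THF, −78 °C; then ClCO2Et, −78 °C to rt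
Reagents that add atoms: ethyl chloroformate CCOC(=O)Cl
Why: C-acylation of a non-stabilised ylide by a chloroformate, the second equivalent of base removing the now acidic α-proton to give the shelf-stable ester ylide.

Step 7
Reactants: 11 (R)-(−)-linalool
Product: 12 triethyl{[(3R)-3,7-dimethylocta-1,6-dien-3-yl]oxy}silane
Conditions: TESOTf, 2,6-lutidine, CH2Cl2, −78 to 0 °C
Reagents that add atoms: triethylsilyl triflate CC[Si](CC)(CC)OS(=O)(=O)C(F)(F)F
Why: Silyl triflate silylation of a tertiary alcohol; the bulky ether later steers the conjugate addition and the stereocentre (future C8) is not touched.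

Step 8
Reactants: 12 triethyl{[(3R)-3,7-dimethylocta-1,6-dien-3-yl]oxy}silane
Product: 14 (6R)-2,6-dimethyl-6-(triethylsilyloxy)octa-1,7-dien-3-one, via allylic hydroperoxide 13 (not isolated)
Conditions: O2, hν (visible), tetraphenylporphyrin (cat.), Ac2O, pyridine, DMAP (cat.), CH2Cl2, 0 °C
Reagents that add atoms: oxygen O=O
Why: Schenck ene reaction of singlet oxygen at the only electron-rich (trisubstituted) alkene followed by base-induced dehydration of the acetylated secondary hydroperoxide (Kornblum–DeLaMare type) gives the isopropenyl ketone, the isomer from the competing ene pathway being removed by chromatography.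

Step 9
Reactants: 14 (6R)-2,6-dimethyl-6-(triethylsilyloxy)octa-1,7-dien-3-one
Product: 15 (4R)-2,4-dimethyl-4-(triethylsilyloxy)cyclohex-2-en-1-one
Conditions: Hoveyda–Grubbs 2nd-generation catalyst (cat.), toluene, 80 °C
Reagents that add atoms: none
Why: Ring-closing metathesis of the vinyl carbinol ether with the methacryloyl-type alkene closes six-membered ring B as a 2-methylcyclohexenone and is driven by loss of ethene; the C8 stereocentre is untouched.

Step 10
Reactants: 15 (4R)-2,4-dimethyl-4-(triethylsilyloxy)cyclohex-2-en-1-one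
Product: 16 {[(3R,4R)-3-[2-(1,3-dioxolan-2-yl)ethyl]-2,4-dimethyl-4-(triethylsilyloxy)cyclohex-1-en-1-yl]oxy}trimethylsilane
Conditions: [2-(1,3-dioxolan-2-yl)ethyl]MgBr, CuBr·SMe2 (cat.), TMSCl, HMPA, THF, −78 °C
Reagents that add atoms: [2-(1,3-dioxolan-2-yl)ethyl]magnesium bromide Br[Mg]CCC1OCCO1; chlorotrimethylsilane C[Si](C)(C)Cl
Why: Chlorosilane-accelerated copper-catalysed conjugate addition of a Grignard reagent; attack on C9 antiperiplanar to the pseudo-axial C8–O bond and away from the bulky silyl ether sets C9 trans to oxygen, and the enolate is caught regiospecifically.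

Step 11
Reactants: 16 {[(3R,4R)-3-[2-(1,3-dioxolan-2-yl)ethyl]-2,4-dimethyl-4-(triethylsilyloxy)cyclohex-1-en-1-yl]oxy}trimethylsilane
Product: 18 (2R,3R,4R)-2-allyl-3-[2-(1,3-dioxolan-2-yl)ethyl]-2,4-dimethyl-4-(triethylsilyloxy)cyclohexan-1-one, via lithium enolate 17 (not isolated)
Conditions: MeLi, THF, 0 °C; then allyl bromide, DMPU, −78 to 0 °C
Reagents that add atoms: allyl bromide C=CCBr
Why: Methyllithium frees the tetrasubstituted lithium enolate and the reactive allylic bromide enters at C10 on the face opposite to the neighbouring C9 side chain (vicinal trans alkylation), which sets the quaternary centre.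

Step 12
Reactants: 18 (2R,3R,4R)-2-allyl-3-[2-(1,3-dioxolan-2-yl)ethyl]-2,4-dimethyl-4-(triethylsilyloxy)cyclohexan-1-one
Product: 20 (2R,3R,4R)-3-[2-(1,3-dioxolan-2-yl)ethyl]-2,4-dimethyl-2-(4-methylpent-4-en-1-yl)-4-(triethylsilyloxy)cyclohexan-1-one, via B-alkyl-9-BBN 19 (not isolated)
Conditions: 9-BBN, THF, rt; then 2-bromopropene, Pd(dppf)Cl2 (cat.), aq NaOH, THF, 50 °C
Reagents that add atoms: 2-bromopropene C=C(C)Br
Why: Anti-Markovnikov hydroboration of the only alkene and B-alkyl Suzuki–Miyaura coupling extend the allyl group to the 4-methylpent-4-enyl chain without touching any stereocentre.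

Step 13
Reactants: 20 (2R,3R,4R)-3-[2-(1,3-dioxolan-2-yl)ethyl]-2,4-dimethyl-2-(4-methylpent-4-en-1-yl)-4-(triethylsilyloxy)cyclohexan-1-one
Product: 21 N-tosylhydrazone of ketone 20 (C=N geometry not defined)
Conditions: TsNHNH2, PPTS (cat.), 4 Å MS, THF, 50 °C
Reagents that add atoms: p-toluenesulfonyl hydrazide Cc1ccc(cc1)S(=O)(=O)NN
Why: Acid-catalysed condensation of the ketone to the sulfonylhydrazone under water-free conditions that spare acetal and silyl ether; the C=N geometry is of no consequence.

Step 14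
Reactants: 21 N-tosylhydrazone of ketone 20
Product: 24 triethyl{[(1R,2R,4aS,8aS)-1-[2-(1,3-dioxolan-2-yl)ethyl]-2,5,5,8a-tetramethyldecahydronaphthalen-2-yl]oxy}silane, via hydrazide 22 (not isolated), via diazene 23 (not isolated)
Conditions: Fe(acac)3 (substoichiometric), PhSiH3, EtOH, 60 °C; then NaOAc, 80 °C
Reagents that add atoms: none
Why: Proposed new method: an iron hydride made from Fe(acac)3 and PhSiH3 transfers H• to the CH2 terminus of the only C=C bond (Markovnikov MHAT), so that the isopropenyl end becomes the nucleophilic tertiary C4 radical carrying both methyl groups, and this radical adds to the electrophilic C5 of the C=N bond, a union of two carbons that are both acceptor sites in polar terms. The closest known reaction types are the Fe-MHAT hydromethylation of alkenes through formaldehyde sulfonylhydrazone, the MHAT cyclisation of alkene-tethered ketones and hydrazones, and radical cyclisation onto N-aziridinylimines; new is the use of a hindered ring-ketone hydrazone with loss of N2 to leave a ring-fusion C–H. Ring A closes in the 6-exo-trig mode on C=N (C4–C5 bond), helped by the quaternary C10 in the tether (Thorpe–Ingold effect) and by the irreversibility of addition to C=N. Reduction of the hydrazinyl radical gives hydrazide 22, acetate-assisted loss of sulfinate gives diazene 23, and this loses N2 by a radical chain through the planar tertiary C5 radical. C5 is the only new stereocentre and is set in the last H-atom transfer, which comes from the α face opposite to the axial C10 methyl and the axial C4 methyl and gives the more stable trans-decalin, so both hydrazone geometries and both C5 epimers of 22 converge on one product. The step needs chemoselective HAT and a cyclisation faster than reduction of the C4 radical: 21 holds a single alkene, no other radical acceptor lies within reach, and silyl ether and acetal are inert to the iron hydride.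

Step 15
Reactants: 24 triethyl{[(1R,2R,4aS,8aS)-1-[2-(1,3-dioxolan-2-yl)ethyl]-2,5,5,8a-tetramethyldecahydronaphthalen-2-yl]oxy}silane
Product: 25 3-[(1R,2R,4aS,8aS)-2,5,5,8a-tetramethyl-2-(triethylsilyloxy)decahydronaphthalen-1-yl]propanal
Conditions: PPTS (cat.), acetone/H2O, 50 °C
Reagents that add atoms: water O
Why: Mild acid hydrolysis of the dioxolane, which is far more labile than the hindered tertiary silyl ether.

Step 16
Reactants: 25 3-[(1R,2R,4aS,8aS)-2,5,5,8a-tetramethyl-2-(triethylsilyloxy)decahydronaphthalen-1-yl]propanal; 10 ethyl 4-[(1S)-2,2-dimethyl-6-methylidenecyclohexyl]-2-(triphenyl-λ5-phosphanylidene)butanoate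
Product: 26 ethyl (2E)-2-{2-[(1S)-2,2-dimethyl-6-methylidenecyclohexyl]ethyl}-5-[(1R,2R,4aS,8aS)-2,5,5,8a-tetramethyl-2-(triethylsilyloxy)decahydronaphthalen-1-yl]pent-2-enoate
Conditions: toluene, 100 °C
Reagents that add atoms: none
Why: Wittig reaction of an α-branched ester-stabilised ylide with an unhindered aldehyde, which places the ester trans to the C12 chain (E) and so puts C12 and C15 on the same side as required.

Step 17
Reactants: 26 ethyl (2E)-enoate
Product: 27 (2E)-2-{2-[(1S)-2,2-dimethyl-6-methylidenecyclohexyl]ethyl}-5-[(1R,2R,4aS,8aS)-2,5,5,8a-tetramethyl-2-(triethylsilyloxy)decahydronaphthalen-1-yl]pent-2-en-1-ol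
Conditions: DIBAL-H, CH2Cl2, −78 °C; Rochelle salt work-up
Reagents that add atoms: none
Why: 1,2-Reduction of the conjugated ester by DIBAL-H gives the allylic alcohol with the alkene geometry kept.

Step 18
Reactants: 27 allylic alcohol silyl ether
Product: 28 (1R,2R,4aS,8aS)-1-[(3E)-6-[(1S)-2,2-dimethyl-6-methylidenecyclohexyl]-4-(hydroxymethyl)hex-3-en-1-yl]-2,5,5,8a-tetramethyldecahydronaphthalen-2-ol (target)
Conditions: TBAF, THF, rt
Reagents that add atoms: none
Why: Fluoride cleaves the Si–O bond under non-acidic conditions that leave the exocyclic alkene and the allylic alcohol untouched.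

## Compound list

1 | 3-methylcyclohex-2-en-1-one | CC1=CC(=O)CCC1 | starting material
2 | lithium 3,3-dimethylcyclohex-1-en-1-olate | [Li]OC1=CC(C)(C)CCC1 | intermediate
3 | allyl 3,3-dimethylcyclohex-1-en-1-yl carbonate | C=CCOC(=O)OC1=CC(C)(C)CCC1 | intermediate
4 | (S)-2-allyl-3,3-dimethylcyclohexan-1-one | O=C1CCCC(C)(C)[C@@H]1CC=C | intermediate
5 | (2S)-2-allyl-1,1-dimethyl-3-methylidenecyclohexane | C=C1CCCC(C)(C)[C@@H]1CC=C | intermediate
6 | chlorobis(cyclopentadienyl){3-[(1S)-2,2-dimethyl-6-methylidenecyclohexyl]propyl}zirconium | C=C1CCCC(C)(C)[C@@H]1CCC[Zr](Cl)(C1C=CC=C1)C1C=CC=C1 | intermediate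
7 | (2S)-2-(3-iodopropyl)-1,1-dimethyl-3-methylidenecyclohexane | C=C1CCCC(C)(C)[C@@H]1CCCI | intermediate
8 | {3-[(1S)-2,2-dimethyl-6-methylidenecyclohexyl]propyl}triphenylphosphonium iodide | C=C1CCCC(C)(C)[C@@H]1CCC[P+](c1ccccc1)(c1ccccc1)c1ccccc1.[I-] | intermediate
9 | {3-[(1S)-2,2-dimethyl-6-methylidenecyclohexyl]propylidene}triphenylphosphorane | C=C1CCCC(C)(C)[C@@H]1CCC=P(c1ccccc1)(c1ccccc1)c1ccccc1 | intermediate
10 | ethyl 4-[(1S)-2,2-dimethyl-6-methylidenecyclohexyl]-2-(triphenyl-λ5-phosphanylidene)butanoate | C=C1CCCC(C)(C)[C@@H]1CCC(C(=O)OCC)=P(c1ccccc1)(c1ccccc1)c1ccccc1 | intermediate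
11 | (R)-(−)-linalool | CC(C)=CCC[C@@](C=C)(C)O | starting material
12 | triethyl{[(3R)-3,7-dimethylocta-1,6-dien-3-yl]oxy}silane | CC(C)=CCC[C@@](C=C)(C)O[Si](CC)(CC)CC | intermediate
13 | (6R)-3-hydroperoxy-2,6-dimethyl-6-(triethylsilyloxy)octa-1,7-diene (C3 epimers) | C=C(C)C(OO)CC[C@@](C=C)(C)O[Si](CC)(CC)CC | intermediate
14 | (6R)-2,6-dimethyl-6-(triethylsilyloxy)octa-1,7-dien-3-one | C=C(C)C(=O)CC[C@@](C=C)(C)O[Si](CC)(CC)CC | intermediate
15 | (4R)-2,4-dimethyl-4-(triethylsilyloxy)cyclohex-2-en-1-one | CC1=C[C@](C)(O[Si](CC)(CC)CC)CCC1=O | intermediate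
16 | {[(3R,4R)-3-[2-(1,3-dioxolan-2-yl)ethyl]-2,4-dimethyl-4-(triethylsilyloxy)cyclohex-1-en-1-yl]oxy}trimethylsilane | C[Si](C)(C)OC1=C(C)[C@@H](CCC2OCCO2)[C@](C)(O[Si](CC)(CC)CC)CC1 | intermediate
17 | lithium enolate corresponding to 16 | [Li]OC1=C(C)[C@@H](CCC2OCCO2)[C@](C)(O[Si](CC)(CC)CC)CC1 | intermediate
18 | (2R,3R,4R)-2-allyl-3-[2-(1,3-dioxolan-2-yl)ethyl]-2,4-dimethyl-4-(triethylsilyloxy)cyclohexan-1-one | C=CC[C@@]1(C)C(=O)CC[C@@](C)(O[Si](CC)(CC)CC)[C@@H]1CCC1OCCO1 | intermediate
19 | B-alkyl-9-BBN adduct of 18 (boron on the terminal carbon of the former allyl group) | C(CC[C@@]1(C)C(=O)CC[C@@](C)(O[Si](CC)(CC)CC)[C@@H]1CCC1OCCO1)B1C2CCCC1CCC2 | intermediate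
20 | (2R,3R,4R)-3-[2-(1,3-dioxolan-2-yl)ethyl]-2,4-dimethyl-2-(4-methylpent-4-en-1-yl)-4-(triethylsilyloxy)cyclohexan-1-one | C=C(C)CCC[C@@]1(C)C(=O)CC[C@@](C)(O[Si](CC)(CC)CC)[C@@H]1CCC1OCCO1 | intermediate
21 | N-tosylhydrazone of 20 | C=C(C)CCC[C@@]1(C)C(=NNS(=O)(=O)c2ccc(C)cc2)CC[C@@](C)(O[Si](CC)(CC)CC)[C@@H]1CCC1OCCO1 | intermediate
22 | ring-closed hydrazide: 24 with NHNHTs in place of H at C5 (both C5 epimers) | O1CCOC1CC[C@@H]1[C@@]2(C)CCCC(C)(C)C2(NNS(=O)(=O)c3ccc(C)cc3)CC[C@@]1(C)O[Si](CC)(CC)CC | intermediate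
23 | diazene: 24 with N=NH in place of H at C5 | O1CCOC1CC[C@@H]1[C@@]2(C)CCCC(C)(C)C2(N=N)CC[C@@]1(C)O[Si](CC)(CC)CC | intermediate
24 | triethyl{[(1R,2R,4aS,8aS)-1-[2-(1,3-dioxolan-2-yl)ethyl]-2,5,5,8a-tetramethyldecahydronaphthalen-2-yl]oxy}silane | O1CCOC1CC[C@@H]1[C@@]2(C)CCCC(C)(C)[C@@H]2CC[C@@]1(C)O[Si](CC)(CC)CC | intermediate
25 | 3-[(1R,2R,4aS,8aS)-2,5,5,8a-tetramethyl-2-(triethylsilyloxy)decahydronaphthalen-1-yl]propanal | O=CCC[C@@H]1[C@@]2(C)CCCC(C)(C)[C@@H]2CC[C@@]1(C)O[Si](CC)(CC)CC | intermediate
26 | ethyl (2E)-2-{2-[(1S)-2,2-dimethyl-6-methylidenecyclohexyl]ethyl}-5-[(1R,2R,4aS,8aS)-2,5,5,8a-tetramethyl-2-(triethylsilyloxy)decahydronaphthalen-1-yl]pent-2-enoate | C=C1CCCC(C)(C)[C@@H]1CC/C(=C\CC[C@@H]1[C@@]2(C)CCCC(C)(C)[C@@H]2CC[C@@]1(C)O[Si](CC)(CC)CC)C(=O)OCC | intermediate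
27 | (2E)-2-{2-[(1S)-2,2-dimethyl-6-methylidenecyclohexyl]ethyl}-5-[(1R,2R,4aS,8aS)-2,5,5,8a-tetramethyl-2-(triethylsilyloxy)decahydronaphthalen-1-yl]pent-2-en-1-ol | C=C1CCCC(C)(C)[C@@H]1CC/C(=C\CC[C@@H]1[C@@]2(C)CCCC(C)(C)[C@@H]2CC[C@@]1(C)O[Si](CC)(CC)CC)CO | intermediate
28 | (1R,2R,4aS,8aS)-1-[(3E)-6-[(1S)-2,2-dimethyl-6-methylidenecyclohexyl]-4-(hydroxymethyl)hex-3-en-1-yl]-2,5,5,8a-tetramethyldecahydronaphthalen-2-ol | C=C1CCCC(C)(C)[C@@H]1CC/C(=C\CC[C@@H]1[C@@]2(C)CCCC(C)(C)[C@@H]2CC[C@@]1(C)O)CO | target

## Step count and risks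

Total step count: 18. Longest linear sequence: 12 steps (steps 7–18).

**1. Step 14 (Proposed new method).**
- What may go wrong: the tertiary C4 radical may be reduced (net hydrogenation of the alkene) before the very congested C4–C5 bond forms, or hydrogen delivery to the C5 radical may lack facial selectivity.
- Fallback (known chemistry), from 20 back to 24: MHAT cyclisation of the alkene onto the free C5 ketone (Fe(acac)3, PhSiH3, EtOH) should give the ring-fusion tertiary alcohol F1. Dehydration (Burgess reagent or SOCl2/pyridine) can only run towards C6 because C4 and C10 are quaternary, and gives the Δ5(6)-octalin F2. HAT hydrogenation under thermodynamic control (Mn(dpm)3, PhSiH3, TBHP), or H2/Pd–C from the α face, returns to 24.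

**2. Step 10.**
- What may go wrong: sluggish 1,4-addition at the neopentyl-type β-carbon of an α-methyl enone, competing 1,2-addition, or poor facial selectivity.
- Fallback, from 15 back to 16: a tin-free Giese radical addition of 2-(2-bromoethyl)-1,3-dioxolane ((TMS)3SiH, AIBN, benzene, 80 °C) is less sensitive to crowding at the β-carbon and should give the saturated ketone F3 (C10 epimers, side chain trans to the silyl ether). Equilibrating enolisation (KH, THF) and silylation with TMSCl give the more substituted silyl enol ether, which is 16.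

**3. Step 2.**
- What may go wrong: erosion of enantioselectivity at the hindered α-carbon, or loss of the enolate by protonation or double allylation.
- Fallback, from 1 back to 4: conjugate methylation as in step 1 but with TMSCl as trap gives the silyl enol ether F4. MeLi regenerates lithium enolate 2, which is allylated with allyl bromide in toluene in the presence of a stoichiometric chiral tetradentate amine ligand (ligand-controlled enantioselective alkylation of a lithium enolate) to give 4.

## Further compounds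

F1 | step 14 | (1R,2R,8aR)-1-[2-(1,3-dioxolan-2-yl)ethyl]-2,5,5,8a-tetramethyl-2-(triethylsilyloxy)octahydronaphthalen-4a(2H)-ol (C5 configuration open) | O1CCOC1CC[C@@H]1[C@@]2(C)CCCC(C)(C)C2(O)CC[C@@]1(C)O[Si](CC)(CC)CC
F2 | step 14 | Δ5(6)-octalin: 24 with a C5=C6 double bond | O1CCOC1CC[C@@H]1[C@@]2(C)CCCC(C)(C)C2=CC[C@@]1(C)O[Si](CC)(CC)CC
F3 | step 10 | (3R,4R)-3-[2-(1,3-dioxolan-2-yl)ethyl]-2,4-dimethyl-4-(triethylsilyloxy)cyclohexan-1-one (C2 epimers) | CC1C(=O)CC[C@@](C)(O[Si](CC)(CC)CC)[C@@H]1CCC1OCCO1
F4 | step 2 | [(3,3-dimethylcyclohex-1-en-1-yl)oxy]trimethylsilane | C[Si](C)(C)OC1=CC(C)(C)CCC1
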